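**Plan**

- Retrosynthetic cuts: the dihydrofuran is opened at C7–C(naphthyl) (Friedel–Crafts) and C6–O (carbenoid O–H insertion), giving naphthol 30 and diazo ketone 18. Ring B is cut at C7–C8 (acylation). Ring A is contracted to a cyclopentane by taking C4 out from between C3 and C5. The C5–C6 and C10–aryl bonds are then cut (enolate alkylation, conjugate addition).
- Enabling feature: in ring A the oxygen-bearing C3 lies next to the gem-dimethyl carbon C4, which is bonded to the ring-fusion carbon C5. This is the retron of a 1,2-shift of C5 from a cyclopentanol carbon (C3) to a Me2C+ centre (C4).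
- Forward order: the cyclopentane (C3, C2, C1, C10, C5) is made first; ring A follows by one-carbon enlargement; ring B by Friedel–Crafts acylation; the naphthalene half comes from a tetralone; the dihydrofuran is closed last by O–H insertion and cationic C7–aryl closure.
- Stereochemistry: C10 comes from a chiral copper catalyst. C5 comes from enolate alkylation anti to the aryl group and is carried with retention through the shift. C3 comes from axial hydride delivery, C6 from equilibration next to the C7 ketone, and C7 from the cis fusion of the five-membered ring.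

Key step: step 6

Remark: abietane numbering (C1–C20, rings A, B, C) is used for the hinokiol half. The carbinol centre of 12 and the C7 centre of 33 are erased in the following steps, so only the expected epimer is drawn.

**Part A: hinokiol half**

Step 1
Reactants: 1 methyl 4-bromo-2-methoxybenzoate
Product: 2 2-(4-bromo-2-methoxyphenyl)propan-2-ol
Conditions: MeMgBr (3 equiv), THF, 0 °C → rt; aq. NH4Cl
Reagents that add atoms: methylmagnesium bromide, C[Mg]Br
Why: Double Grignard addition to the ester should give the tertiary benzylic alcohol, the aryl bromide being inert to MeMgBr at this temperature.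

Step 2
Reactants: 2 2-(4-bromo-2-methoxyphenyl)propan-2-ol
Product: 3 4-bromo-2-methoxy-1-(propan-2-yl)benzene
Conditions: Et3SiH (2 equiv), CF3CO2H, CH2Cl2, 0 °C → rt
Reagents that add atoms: none
Why: Ionic hydrogenation, in which the acid ionises the ortho-methoxy-stabilised tertiary benzylic alcohol and the silane delivers hydride, should give the isopropyl group.

Step 3
Reactants: 3 4-bromo-2-methoxy-1-(propan-2-yl)benzene; 4 3-methylcyclopent-2-en-1-one
Product: 8 (S)-{[3-(4-isopropyl-3-methoxyphenyl)-3-methylcyclopent-1-en-1-yl]oxy}trimethylsilane, via aryllithium 5 (not isolated), via aryldimethylalane 6 (not isolated), via aluminium enolate 7 (not isolated)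
Conditions: n-BuLi, THF, −78 °C; Me2AlCl, −78 → 0 °C; 4, copper thiophene-2-carboxylate (10 mol %), chiral BINOL-derived phosphoramidite ligand (11 mol %, the enantiomer that gives the S centre), Et2O, −20 °C; TMSOTf, −20 °C → rt
Reagents that add atoms: trimethylsilyl trifluoromethanesulfonate, C[Si](C)(C)OS(=O)(=O)C(F)(F)F
Why: Bromine–lithium exchange, transmetalation to aluminium and copper-catalysed asymmetric conjugate addition (aryl transfers in preference to methyl) should create the benzylic quaternary centre C10 under control of the chiral ligand, and O-silylation fixes the enolate on the C3–C5 side.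

Step 4
Reactants: 8 (S)-{[3-(4-isopropyl-3-methoxyphenyl)-3-methylcyclopent-1-en-1-yl]oxy}trimethylsilane; 9 tert-butyl bromoacetate
Product: 11 tert-butyl 2-[(1R,2S)-2-(4-isopropyl-3-methoxyphenyl)-2-methyl-5-oxocyclopentyl]acetate, via lithium enolate 10 (not isolated)
Conditions: MeLi, THF, 0 °C; 9, −78 → −20 °C
Reagents that add atoms: none
Why: The regiodefined lithium enolate released by silicon–lithium exchange should be alkylated by the reactive α-bromo ester on the face anti to the aryl group of the neighbouring quaternary carbon, so that the acetate arm ends cis to the methyl group and C5 is set (enolate alkylation).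

Step 5
Reactants: 11 tert-butyl 2-[(1R,2S)-2-(4-isopropyl-3-methoxyphenyl)-2-methyl-5-oxocyclopentyl]acetate
Product: 12 tert-butyl 2-[(1R,2S,5S)-5-hydroxy-2-(4-isopropyl-3-methoxyphenyl)-2-methyl-5-(prop-1-en-2-yl)cyclopentyl]acetate
Conditions: isopropenylmagnesium bromide, CeCl3, THF, −78 °C; aq. NH4Cl at −78 °C
Reagents that add atoms: isopropenylmagnesium bromide, CC(=C)[Mg]Br
Why: Organocerium 1,2-addition should suppress enolisation of the hindered ketone and spare the tert-butyl ester, with attack expected anti to the C5 arm, although the new carbinol centre is erased in step 6.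

Step 6
Reactants: 12 tert-butyl 2-[(1R,2S,5S)-5-hydroxy-2-(4-isopropyl-3-methoxyphenyl)-2-methyl-5-(prop-1-en-2-yl)cyclopentyl]acetate
Product: 13 tert-butyl 2-[(1R,6S)-6-(4-isopropyl-3-methoxyphenyl)-2,2,6-trimethyl-3-oxocyclohexyl]acetate
Conditions: (R,R)-N,N′-bis(3,5-di-tert-butylsalicylidene)-1,2-cyclohexanediaminocobalt (5 mol %), N-fluoro-2,4,6-trimethylpyridinium triflate (1.5 equiv), PhSiH3 (1.5 equiv), acetone, 0 °C → rt
Reagents that add atoms: none
Why: A cobalt hydride formed from the salen complex, the N-fluoropyridinium oxidant and PhSiH3 should transfer a hydrogen atom to the CH2 terminus of the isopropenyl group, and the tertiary C4 radical is oxidised through an alkylcobalt species to the C4 cation (radical–polar crossover); C5 then shifts from the carbinol carbon C3 to C4 while C3 becomes the carbonyl, a semipinacol 1,2-shift that enlarges the cyclopentane (C3, C2, C1, C10, C5) to ring A (C10, C1, C2, C3, C4, C5) and installs the gem-dimethyl carbon. The closest known reaction types are the hydrogen-atom-transfer-initiated radical–polar crossover semipinacol rearrangement of tertiary allylic alcohols, ring expansions of 1-alkenylcycloalkanols included, and the classical pinacol enlargement of 1-(2-hydroxyprop-2-yl)cyclopentanols to 2,2-dimethylcyclohexanones. No ring is closed in the usual sense, because ring A arises by insertion of C4 into the C3–C5 bond of the five-membered ring. No new stereocentre is formed: C5 migrates with retention, so the trans relation of H-5 and the C10 methyl group set in steps 3 and 4 is carried into ring A, and the carbinol centre disappears. The step needs chemoselective activation of the 1,1-disubstituted alkene beside the anisole ring and the ester, which the polarity and steric preference of the metal hydride should secure, and migration of C5 instead of C2, which the higher migratory aptitude of the more substituted carbon should secure.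

Step 7
Reactants: 13 tert-butyl 2-[(1R,6S)-6-(4-isopropyl-3-methoxyphenyl)-2,2,6-trimethyl-3-oxocyclohexyl]acetate
Product: 14 12-methoxyabieta-8,11,13-triene-3,7-dione
Conditions: P2O5/MeSO3H (1:10 w/w), 50 °C
Reagents that add atoms: none
Why: The acid should remove the tert-butyl group and the resulting acylium ion should acylate the arene intramolecularly (Friedel–Crafts acylation) at C8, the position para to the methoxy group, closing ring B without touching C5 or C10.

Step 8
Reactants: 14 12-methoxyabieta-8,11,13-triene-3,7-dione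
Product: 15 3β-hydroxy-12-methoxyabieta-8,11,13-trien-7-one
Conditions: NaBH4 (0.5 equiv), MeOH/CH2Cl2, −40 °C
Reagents that add atoms: none
Why: The saturated C3 ketone should be reduced faster than the para-methoxy-conjugated aryl ketone, with axial hydride delivery from the α face giving the equatorial 3β-alcohol (chemoselective borohydride reduction).

Step 9
Reactants: 15 3β-hydroxy-12-methoxyabieta-8,11,13-trien-7-one
Product: 16 3β-(tert-butyldimethylsilyloxy)-12-methoxyabieta-8,11,13-trien-7-one
Conditions: TBSOTf, 2,6-lutidine, CH2Cl2, −78 → 0 °C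
Reagents that add atoms: tert-butyldimethylsilyl trifluoromethanesulfonate, CC(C)(C)[Si](C)(C)OS(=O)(=O)C(F)(F)F
Why: Silylation with the silyl triflate should mask the only O–H group that could compete in the carbenoid step.

Step 10
Reactants: 16 3β-(tert-butyldimethylsilyloxy)-12-methoxyabieta-8,11,13-trien-7-one
Product: 18 3β-(tert-butyldimethylsilyloxy)-6-diazo-12-methoxyabieta-8,11,13-trien-7-one, via trifluoroacetyl ketone 17 (not isolated)
Conditions: LiN(SiMe3)2, THF, −78 °C; CF3CO2CH2CF3; then MsN3, Et3N, H2O (1 equiv), MeCN, rt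
Reagents that add atoms: methanesulfonyl azide, CS(=O)(=O)N=[N+]=[N-]
Why: In this deacylative Regitz-type diazo transfer the only enolisable site of the ketone, C6, is trifluoroacetylated and then accepts the diazo group from the sulfonyl azide with loss of the trifluoroacetyl group.

**Part B: naphthol half**

Step 11
Reactants: 19 6-methoxy-3,4-dihydronaphthalen-1(2H)-one
Product: 20 6-methoxy-2-methyl-3,4-dihydronaphthalen-1(2H)-one (racemic)
Conditions: LiN(iPr)2, THF, −78 °C; MeI, −78 → 0 °C
Reagents that add atoms: iodomethane, CI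
Why: The lithium enolate should be methylated at C2, the only enolisable position (enolate alkylation).

Step 12
Reactants: 20 6-methoxy-2-methyl-3,4-dihydronaphthalen-1(2H)-one
Product: 21 6-methoxy-2-methylnaphthalen-1-ol
Conditions: Pd(OCOCF3)2 (5 mol %), 2-(dimethylamino)pyridine (10 mol %), TsOH (20 mol %), O2 (1 atm), DMSO, 80 °C
Reagents that add atoms: none
Why: Palladium-catalysed aerobic dehydrogenation of the cyclohexanone ring followed by tautomerisation should aromatise the tetralone to the 1-naphthol.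

Step 13
Reactants: 21 6-methoxy-2-methylnaphthalen-1-ol
Product: 22 6-methoxy-2-methylnaphthalen-1-yl trifluoromethanesulfonate
Conditions: Tf2O, pyridine, CH2Cl2, 0 °C
Reagents that add atoms: trifluoromethanesulfonic anhydride, O=S(=O)(OS(=O)(=O)C(F)(F)F)C(F)(F)F
Why: O-Triflation should turn the naphthol into an electrophile for palladium coupling.

Step 14
Reactants: 22 6-methoxy-2-methylnaphthalen-1-yl trifluoromethanesulfonate; 23 4-methylpent-1-en-3-ol
Product: 24 1-(6-methoxy-2-methylnaphthalen-1-yl)-4-methylpentan-3-one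
Conditions: Pd(OAc)2 (5 mol %), LiCl (3 equiv), iPr2NEt, DMF, 90 °C
Reagents that add atoms: none
Why: In this Heck reaction with a secondary allylic alcohol the arylpalladium species adds to the terminal alkene carbon and β-hydride elimination towards the carbinol gives the enol, and hence the saturated ketone side chain, in one step.

Step 15
Reactants: 24 1-(6-methoxy-2-methylnaphthalen-1-yl)-4-methylpentan-3-one
Product: 25 2-[2-(6-methoxy-2-methylnaphthalen-1-yl)ethyl]-2-(propan-2-yl)-1,3-dioxolane
Conditions: ethane-1,2-diol, TsOH (cat.), toluene, reflux, water separator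
Reagents that add atoms: ethane-1,2-diol, OCCO
Why: Ketalisation should mask the side-chain ketone against the borohydride of step 21.

Step 16
Reactants: 25 2-[2-(6-methoxy-2-methylnaphthalen-1-yl)ethyl]-2-(propan-2-yl)-1,3-dioxolane
Product: 26 2-[2-(5-bromo-6-methoxy-2-methylnaphthalen-1-yl)ethyl]-2-(propan-2-yl)-1,3-dioxolane
Conditions: NBS, NaHCO3, MeCN, 0 °C, dark
Reagents that add atoms: N-bromosuccinimide, O=C1CCC(=O)N1Br
Why: Electrophilic aromatic bromination should occur at C5, the α-position ortho to the methoxy group and the most activated site of a 2-methoxynaphthalene.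

Step 17
Reactants: 26 2-[2-(5-bromo-6-methoxy-2-methylnaphthalen-1-yl)ethyl]-2-(propan-2-yl)-1,3-dioxolane; 27 4,4,5,5-tetramethyl-2-(prop-1-en-2-yl)-1,3,2-dioxaborolane
Product: 28 2-{2-[6-methoxy-2-methyl-5-(prop-1-en-2-yl)naphthalen-1-yl]ethyl}-2-(propan-2-yl)-1,3-dioxolane
Conditions: [1,1′-bis(diphenylphosphino)ferrocene]dichloropalladium (5 mol %), K2CO3, 1,4-dioxane/H2O, 90 °C
Reagents that add atoms: none
Why: Suzuki–Miyaura coupling should install the three-carbon unit at the hindered C5 as an alkenyl group, which avoids the isomerisation of a secondary alkyl metal.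

Step 18
Reactants: 28 2-{2-[6-methoxy-2-methyl-5-(prop-1-en-2-yl)naphthalen-1-yl]ethyl}-2-(propan-2-yl)-1,3-dioxolane
Product: 29 2-{2-[6-methoxy-2-methyl-5-(propan-2-yl)naphthalen-1-yl]ethyl}-2-(propan-2-yl)-1,3-dioxolane
Conditions: H2 (1 atm), Pd/C (palladium on carbon, 10 wt %), EtOAc, rt
Reagents that add atoms: none
Why: Catalytic hydrogenation of the 1,1-disubstituted alkene should give the isopropyl group without reducing the naphthalene.

Step 19
Reactants: 29 2-{2-[6-methoxy-2-methyl-5-(propan-2-yl)naphthalen-1-yl]ethyl}-2-(propan-2-yl)-1,3-dioxolane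
Product: 30 1-isopropyl-6-methyl-5-{2-[2-(propan-2-yl)-1,3-dioxolan-2-yl]ethyl}naphthalen-2-ol
Conditions: NaSEt, DMF, 130 °C; dilute HCl to pH 6 at 0 °C
Reagents that add atoms: none
Why: Thiolate SN2 demethylation should free the naphthol under basic conditions that leave the dioxolane intact.

**Part C: union and completion**

Step 20
Reactants: 18 3β-(tert-butyldimethylsilyloxy)-6-diazo-12-methoxyabieta-8,11,13-trien-7-one; 30 1-isopropyl-6-methyl-5-{2-[2-(propan-2-yl)-1,3-dioxolan-2-yl]ethyl}naphthalen-2-ol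
Product: 32 6α-(aryloxy)-3β-(tert-butyldimethylsilyloxy)-12-methoxyabieta-8,11,13-trien-7-one (aryl = the naphthalen-2-yl group of 30), via 6β-epimer 31 (not isolated)
Conditions: Rh2(OAc)4 (2 mol %), 30 (1.5 equiv), CH2Cl2, rt, slow addition of 18; then DBU (0.3 equiv), rt
Reagents that add atoms: none
Why: Rhodium-carbenoid O–H insertion should form the hindered C6–O aryl ether without an SN2 displacement, and base equilibration through the enol should give the equatorial 6α ether because the 6β isomer suffers a 1,3-diaxial clash with the C10 methyl group.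

Step 21
Reactants: 32 6α-(aryloxy)-3β-(tert-butyldimethylsilyloxy)-12-methoxyabieta-8,11,13-trien-7-one
Product: 33 6α-(aryloxy)-3β-(tert-butyldimethylsilyloxy)-12-methoxyabieta-8,11,13-trien-7β-ol
Conditions: NaBH4, MeOH/THF, 0 °C
Reagents that add atoms: none
Why: Borohydride should reduce the only free ketone, the side-chain ketone being masked as the dioxolane, and either C7 epimer serves because this centre is ionised in the next step.

Step 22
Reactants: 33 6α-(aryloxy)-3β-(tert-butyldimethylsilyloxy)-12-methoxyabieta-8,11,13-trien-7β-ol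
Product: 34 the 12-O-methyl, 3-O-tert-butyldimethylsilyl, side-chain dioxolane derivative of the target (6α-O, 7α-C cis-fused dihydronaphthofuran)
Conditions: CF3CO2H (3 equiv), CH2Cl2, −20 → 0 °C
Reagents that add atoms: none
Why: Ionisation of the para-methoxybenzylic alcohol should give the C7 cation, which is captured by the only free ortho position of the naphthyl ether (intramolecular Friedel–Crafts alkylation), and the cis fusion imposed by the five-membered ring places the new C7–aryl bond on the α face defined by the C6–O bond.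

Step 23
Reactants: 34 the 12-O-methyl, 3-O-tert-butyldimethylsilyl, side-chain dioxolane derivative of the target
Product: 35 target CNP0584944.1
Conditions: BBr3 (6 equiv), CH2Cl2, −78 → 0 °C; aq. NaHCO3
Reagents that add atoms: water (work-up, supplies the ketone oxygen when the opened dioxolane is hydrolysed), O
Why: Lewis-acid ether cleavage should remove the aryl methyl ether, the silyl ether and the dioxolane in one operation, the alkyl aryl ether of the dihydrofuran at the hindered, non-benzylic C6 being slower to open.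

**Compound list**

1 | methyl 4-bromo-2-methoxybenzoate | COC(=O)c1ccc(Br)cc1OC | starting material
2 | 2-(4-bromo-2-methoxyphenyl)propan-2-ol | COc1cc(Br)ccc1C(C)(C)O | intermediate
3 | 4-bromo-2-methoxy-1-(propan-2-yl)benzene | COc1cc(Br)ccc1C(C)C | intermediate
4 | 3-methylcyclopent-2-en-1-one | CC1=CC(=O)CC1 | starting material
5 | (4-isopropyl-3-methoxyphenyl)lithium | [Li]c1ccc(C(C)C)c(OC)c1 | intermediate
6 | (4-isopropyl-3-methoxyphenyl)dimethylalane | C[Al](C)c1ccc(C(C)C)c(OC)c1 | intermediate
7 | dimethylaluminium (S)-3-(4-isopropyl-3-methoxyphenyl)-3-methylcyclopent-1-en-1-olate | C[Al](C)OC1=C[C@@](C)(c2ccc(C(C)C)c(OC)c2)CC1 | intermediate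
8 | (S)-{[3-(4-isopropyl-3-methoxyphenyl)-3-methylcyclopent-1-en-1-yl]oxy}trimethylsilane | C[Si](C)(C)OC1=C[C@@](C)(c2ccc(C(C)C)c(OC)c2)CC1 | intermediate
9 | tert-butyl bromoacetate | CC(C)(C)OC(=O)CBr | starting material
10 | lithium (S)-3-(4-isopropyl-3-methoxyphenyl)-3-methylcyclopent-1-en-1-olate | [Li]OC1=C[C@@](C)(c2ccc(C(C)C)c(OC)c2)CC1 | intermediate
11 | tert-butyl 2-[(1R,2S)-2-(4-isopropyl-3-methoxyphenyl)-2-methyl-5-oxocyclopentyl]acetate (arm trans to aryl) | O=C1[C@H](CC(=O)OC(C)(C)C)[C@@](C)(c2ccc(C(C)C)c(OC)c2)CC1 | intermediate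
12 | tert-butyl 2-[(1R,2S,5S)-5-hydroxy-2-(4-isopropyl-3-methoxyphenyl)-2-methyl-5-(prop-1-en-2-yl)cyclopentyl]acetate | C=C(C)[C@]1(O)CC[C@](C)(c2ccc(C(C)C)c(OC)c2)[C@H]1CC(=O)OC(C)(C)C | intermediate
13 | tert-butyl 2-[(1R,6S)-6-(4-isopropyl-3-methoxyphenyl)-2,2,6-trimethyl-3-oxocyclohexyl]acetate | O=C1CC[C@](C)(c2ccc(C(C)C)c(OC)c2)[C@@H](CC(=O)OC(C)(C)C)C1(C)C | intermediate
14 | 12-methoxyabieta-8,11,13-triene-3,7-dione (5α-H, 10β-Me) | O=C1C[C@H]2C(C)(C)C(=O)CC[C@]2(C)c2cc(OC)c(C(C)C)cc21 | intermediate
15 | 3β-hydroxy-12-methoxyabieta-8,11,13-trien-7-one | O=C1C[C@H]2C(C)(C)[C@@H](O)CC[C@]2(C)c2cc(OC)c(C(C)C)cc21 | intermediate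
16 | 3β-(tert-butyldimethylsilyloxy)-12-methoxyabieta-8,11,13-trien-7-one | O=C1C[C@H]2C(C)(C)[C@@H](O[Si](C)(C)C(C)(C)C)CC[C@]2(C)c2cc(OC)c(C(C)C)cc21 | intermediate
17 | 3β-(tert-butyldimethylsilyloxy)-12-methoxy-6-(trifluoroacetyl)abieta-8,11,13-trien-7-one (drawn as the 6α diketo tautomer, present mainly as the chelated enol) | O=C1[C@H](C(=O)C(F)(F)F)[C@H]2C(C)(C)[C@@H](O[Si](C)(C)C(C)(C)C)CC[C@]2(C)c2cc(OC)c(C(C)C)cc21 | intermediate
18 | 3β-(tert-butyldimethylsilyloxy)-6-diazo-12-methoxyabieta-8,11,13-trien-7-one | O=C1C(=[N+]=[N-])[C@H]2C(C)(C)[C@@H](O[Si](C)(C)C(C)(C)C)CC[C@]2(C)c2cc(OC)c(C(C)C)cc21 | intermediate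
19 | 6-methoxy-3,4-dihydronaphthalen-1(2H)-one | COc1ccc2C(=O)CCCc2c1 | starting material
20 | 6-methoxy-2-methyl-3,4-dihydronaphthalen-1(2H)-one (racemic) | COc1ccc2C(=O)C(C)CCc2c1 | intermediate
21 | 6-methoxy-2-methylnaphthalen-1-ol | COc1ccc2c(O)c(C)ccc2c1 | intermediate
22 | 6-methoxy-2-methylnaphthalen-1-yl trifluoromethanesulfonate | COc1ccc2c(OS(=O)(=O)C(F)(F)F)c(C)ccc2c1 | intermediate
23 | 4-methylpent-1-en-3-ol (racemic) | C=CC(O)C(C)C | starting material
24 | 1-(6-methoxy-2-methylnaphthalen-1-yl)-4-methylpentan-3-one | COc1ccc2c(CCC(=O)C(C)C)c(C)ccc2c1 | intermediate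
25 | 2-[2-(6-methoxy-2-methylnaphthalen-1-yl)ethyl]-2-(propan-2-yl)-1,3-dioxolane | COc1ccc2c(CCC3(C(C)C)OCCO3)c(C)ccc2c1 | intermediate
26 | 2-[2-(5-bromo-6-methoxy-2-methylnaphthalen-1-yl)ethyl]-2-(propan-2-yl)-1,3-dioxolane | COc1ccc2c(CCC3(C(C)C)OCCO3)c(C)ccc2c1Br | intermediate
27 | 4,4,5,5-tetramethyl-2-(prop-1-en-2-yl)-1,3,2-dioxaborolane | CC(=C)B1OC(C)(C)C(C)(C)O1 | starting material
28 | 2-{2-[6-methoxy-2-methyl-5-(prop-1-en-2-yl)naphthalen-1-yl]ethyl}-2-(propan-2-yl)-1,3-dioxolane | COc1ccc2c(CCC3(C(C)C)OCCO3)c(C)ccc2c1C(C)=C | intermediate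
29 | 2-{2-[6-methoxy-2-methyl-5-(propan-2-yl)naphthalen-1-yl]ethyl}-2-(propan-2-yl)-1,3-dioxolane | COc1ccc2c(CCC3(C(C)C)OCCO3)c(C)ccc2c1C(C)C | intermediate
30 | 1-isopropyl-6-methyl-5-{2-[2-(propan-2-yl)-1,3-dioxolan-2-yl]ethyl}naphthalen-2-ol | Oc1ccc2c(CCC3(C(C)C)OCCO3)c(C)ccc2c1C(C)C | intermediate
31 | 6β-(aryloxy)-3β-(tert-butyldimethylsilyloxy)-12-methoxyabieta-8,11,13-trien-7-one (aryl = naphthalen-2-yl group of 30) | O=C1[C@@H](Oc3ccc4c(CCC5(C(C)C)OCCO5)c(C)ccc4c3C(C)C)[C@H]2C(C)(C)[C@@H](O[Si](C)(C)C(C)(C)C)CC[C@]2(C)c2cc(OC)c(C(C)C)cc21 | intermediate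
32 | 6α-(aryloxy)-3β-(tert-butyldimethylsilyloxy)-12-methoxyabieta-8,11,13-trien-7-one | O=C1[C@H](Oc3ccc4c(CCC5(C(C)C)OCCO5)c(C)ccc4c3C(C)C)[C@H]2C(C)(C)[C@@H](O[Si](C)(C)C(C)(C)C)CC[C@]2(C)c2cc(OC)c(C(C)C)cc21 | intermediate
33 | 6α-(aryloxy)-3β-(tert-butyldimethylsilyloxy)-12-methoxyabieta-8,11,13-trien-7β-ol | O[C@H]1[C@H](Oc3ccc4c(CCC5(C(C)C)OCCO5)c(C)ccc4c3C(C)C)[C@H]2C(C)(C)[C@@H](O[Si](C)(C)C(C)(C)C)CC[C@]2(C)c2cc(OC)c(C(C)C)cc21 | intermediate
34 | 12-O-methyl, 3-O-tert-butyldimethylsilyl, side-chain dioxolane derivative of the target (3β-O, 5α-H, 6α-O, 7α-aryl, 10β-Me) | Cc1ccc2c(C(C)C)c3c(cc2c1CCC1(C(C)C)OCCO1)[C@H]1c2cc(C(C)C)c(OC)cc2[C@@]2(C)CC[C@H](O[Si](C)(C)C(C)(C)C)C(C)(C)[C@@H]2[C@H]1O3 | intermediate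
35 | CNP0584944.1 | Cc1ccc2c(C(C)C)c3c(cc2c1CCC(=O)C(C)C)[C@H]1c2cc(C(C)C)c(O)cc2[C@@]2(C)CC[C@H](O)C(C)(C)[C@@H]2[C@H]1O3 | target

**Totals and risks**

Total step count: 23. Longest linear sequence: 14 steps (steps 1–10, then 20–23).

Steps most likely to fail:

1. Step 6. The C4 cation may be captured by the neighbouring hydroxyl (or the ester oxygen) instead of triggering the shift, or C2 may migrate in place of C5. The fallback sets out from ketone 11 and returns at 13. Corey–Chaykovsky-type isopropylidene transfer to 11 with diphenylsulfonium isopropylide (isopropyldiphenylsulfonium tetrafluoroborate, t-BuLi, DME, −70 °C) should give the spiro-epoxide tert-butyl 2-[5-(4-isopropyl-3-methoxyphenyl)-2,2,5-trimethyl-1-oxaspiro[2.4]heptan-4-yl]acetate F1. BF3·OEt2 (CH2Cl2, −78 °C) should then open the epoxide at the acyclic tertiary carbon and drive the same shift of C5 to give 13.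

2. Step 20. The rhodium carbenoid may undergo a 1,2-hydride shift from C5–H to the enone faster than it inserts into the hindered naphthol O–H. The fallback sets out from ketone 16 and returns at 32 through 31. Ketone 16 is converted (TMSOTf, Et3N, CH2Cl2) to the silyl enol ether 3β-(tert-butyldimethylsilyloxy)-12-methoxy-7-(trimethylsilyloxy)abieta-6,8,11,13-tetraene F2. Rubottom oxidation from the α face (dimethyldioxirane, acetone, −40 °C; then citric acid, MeOH) should give 3β-(tert-butyldimethylsilyloxy)-6α-hydroxy-12-methoxyabieta-8,11,13-trien-7-one F3. Mitsunobu etherification of F3 with naphthol 30 (PPh3, DIAD, toluene) should invert C6 to give 31, which the DBU equilibration of step 20 converts to 32.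

3. Step 22. The C7 cation may be lost by elimination towards the enol ether, with release of the naphthol on work-up, or may attack the isopropyl-bearing ipso carbon. The fallback inverts the order of bond formation; it sets out from ketone 16 and returns at 34.
   - NaBH4 (MeOH, 0 °C) should give 3β-(tert-butyldimethylsilyloxy)-12-methoxyabieta-8,11,13-trien-7β-ol F4.
   - TsOH (cat., toluene, 60 °C) should dehydrate it to 3β-(tert-butyldimethylsilyloxy)-12-methoxyabieta-6,8,11,13-tetraene F5.
   - NBS in aqueous THF should add from the α face to give 6α-bromo-3β-(tert-butyldimethylsilyloxy)-12-methoxyabieta-8,11,13-trien-7β-ol F6.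
   - K2CO3 in MeOH should close it to 3β-(tert-butyldimethylsilyloxy)-6β,7β-epoxy-12-methoxyabieta-8,11,13-triene F7.
   - Naphthol 30 (2 equiv) in (CF3)2CHOH at 0 °C should open the benzylic C7–O bond with inversion (Friedel–Crafts) to give 3β-(tert-butyldimethylsilyloxy)-7α-(3-hydroxy-4-isopropyl-7-methyl-8-{2-[2-(propan-2-yl)-1,3-dioxolan-2-yl]ethyl}naphthalen-2-yl)-12-methoxyabieta-8,11,13-trien-6β-ol F8.
   - Intramolecular Mitsunobu etherification (PPh3, DIAD, toluene, 60 °C) with inversion at C6 should give 34.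

Further compounds
F1 | step 6 | tert-butyl 2-[5-(4-isopropyl-3-methoxyphenyl)-2,2,5-trimethyl-1-oxaspiro[2.4]heptan-4-yl]acetate (ring carbons as in 11, epoxide oxygen cis to the acetate arm) | CC1(C)O[C@]12CC[C@](C)(c3ccc(C(C)C)c(OC)c3)[C@H]2CC(=O)OC(C)(C)C
F2 | step 20 | 3β-(tert-butyldimethylsilyloxy)-12-methoxy-7-(trimethylsilyloxy)abieta-6,8,11,13-tetraene | C[Si](C)(C)OC1=C[C@H]2C(C)(C)[C@@H](O[Si](C)(C)C(C)(C)C)CC[C@]2(C)c2cc(OC)c(C(C)C)cc21
F3 | step 20 | 3β-(tert-butyldimethylsilyloxy)-6α-hydroxy-12-methoxyabieta-8,11,13-trien-7-one | O=C1[C@H](O)[C@H]2C(C)(C)[C@@H](O[Si](C)(C)C(C)(C)C)CC[C@]2(C)c2cc(OC)c(C(C)C)cc21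
F4 | step 22 | 3β-(tert-butyldimethylsilyloxy)-12-methoxyabieta-8,11,13-trien-7β-ol | O[C@H]1C[C@H]2C(C)(C)[C@@H](O[Si](C)(C)C(C)(C)C)CC[C@]2(C)c2cc(OC)c(C(C)C)cc21
F5 | step 22 | 3β-(tert-butyldimethylsilyloxy)-12-methoxyabieta-6,8,11,13-tetraene | C1=C[C@H]2C(C)(C)[C@@H](O[Si](C)(C)C(C)(C)C)CC[C@]2(C)c2cc(OC)c(C(C)C)cc21
F6 | step 22 | 6α-bromo-3β-(tert-butyldimethylsilyloxy)-12-methoxyabieta-8,11,13-trien-7β-ol | O[C@H]1[C@H](Br)[C@H]2C(C)(C)[C@@H](O[Si](C)(C)C(C)(C)C)CC[C@]2(C)c2cc(OC)c(C(C)C)cc21
F7 | step 22 | 3β-(tert-butyldimethylsilyloxy)-6β,7β-epoxy-12-methoxyabieta-8,11,13-triene | [C@H]12O[C@H]1[C@H]1C(C)(C)[C@@H](O[Si](C)(C)C(C)(C)C)CC[C@]1(C)c1cc(OC)c(C(C)C)cc12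
F8 | step 22 | 3β-(tert-butyldimethylsilyloxy)-7α-(3-hydroxy-4-isopropyl-7-methyl-8-{2-[2-(propan-2-yl)-1,3-dioxolan-2-yl]ethyl}naphthalen-2-yl)-12-methoxyabieta-8,11,13-trien-6β-ol | Cc1ccc2c(C(C)C)c(O)c(cc2c1CCC1(C(C)C)OCCO1)[C@H]1c2cc(C(C)C)c(OC)cc2[C@@]2(C)CC[C@H](O[Si](C)(C)C(C)(C)C)C(C)(C)[C@@H]2[C@@H]1O
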